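**Retrosynthetic overview**
- Open the C4–C4a bond of the dihydronaphthalene: this gives an acyclic (S)-4,4-bis(3,4-dimethoxyphenyl)-2,3-dimethylbut-1-ene. C1 then carries two identical aryl groups, so ring closure onto one of them creates C1 under control of the C2 methyl centre (photocatalytic dehydrogenative 6-endo annulation).
- The isopropenyl group comes from an ethyl ester (two MeMgBr, then dehydration).
- The C1–C2 bond comes from SN2 (inversion) of a diarylmethyl anion on the triflate of ethyl (S)-lactate, so C2 is bought in lactate.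
- The diarylmethane comes from veratrole and veratryl alcohol (Friedel–Crafts).
- Ring order: both benzene rings are purchased; the only ring formed is the carbocyclic B-ring, in the last step.

Assumption: the target is numbered as a 1,2-dihydronaphthalene (C1 = aryl-bearing CH, C2 = CH(CH3), C3=C4 = ring alkene); the SMILES is read as the (1R,2S), trans isomer.

Step 1
Reactants: 1 veratrole (1,2-dimethoxybenzene); 2 3,4-dimethoxybenzyl alcohol
Product: 3 bis(3,4-dimethoxyphenyl)methane
Conditions: FeCl3 (5 mol%), 1 in excess (5 equiv), DCE, 60 °C, slow addition of 2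
Reagents that add atoms: none
Why: Friedel–Crafts benzylation: the veratryl cation attacks veratrole para to a methoxy group, and excess veratrole suppresses self-condensation of 2.

Step 2
Reactants: 4 ethyl (S)-lactate
Product: 5 ethyl (2S)-2-{[(trifluoromethyl)sulfonyl]oxy}propanoate
Conditions: Tf2O (1.05 equiv), 2,6-lutidine (1.1 equiv), CH2Cl2, −78 → 0 °C; used directly
Reagents that add atoms: trifluoromethanesulfonic anhydride, O=S(=O)(OS(=O)(=O)C(F)(F)F)C(F)(F)F
Why: O-sulfonylation of the secondary alcohol; no bond to the stereocentre is broken, so configuration is retained.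

Step 3
Reactants: 3 bis(3,4-dimethoxyphenyl)methane; 5 ethyl (2S)-2-{[(trifluoromethyl)sulfonyl]oxy}propanoate
Product: 7 ethyl (2S)-3,3-bis(3,4-dimethoxyphenyl)-2-methylpropanoate, via lithium diarylmethanide 6 (not isolated)
Conditions: 3, n-BuLi (1.0 equiv), THF, 0 °C → rt, 1 h; then cannulated into 5 (1.1 equiv), THF, −78 °C, 30 min
Reagents that add atoms: none
Why: SN2 alkylation: the soft, delocalised diarylmethyl anion displaces the α-carbonyl-activated secondary triflate with inversion at −78 °C (inverse addition keeps excess base away from the product's α-H), so the lactate centre becomes C2 with the required (S) geometry.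

Step 4
Reactants: 7 ethyl (2S)-3,3-bis(3,4-dimethoxyphenyl)-2-methylpropanoate
Product: 9 (3S)-4,4-bis(3,4-dimethoxyphenyl)-2,3-dimethylbutan-2-ol, via methyl ketone 8 (not isolated)
Conditions: MeMgBr (3.5 equiv), LaCl3·2LiCl (30 mol%), THF, 0 °C; H2O quench
Reagents that add atoms: methylmagnesium bromide, C[Mg]Br
Why: Double Grignard addition to the ester through ketone 8; the lanthanum salt favours carbonyl addition over enolisation, so the α-stereocentre is not epimerised.

Step 5
Reactants: 9 (3S)-4,4-bis(3,4-dimethoxyphenyl)-2,3-dimethylbutan-2-ol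
Product: 10 (3S)-4,4-bis(3,4-dimethoxyphenyl)-2,3-dimethylbut-1-ene
Conditions: Burgess reagent (1.5 equiv), benzene, 50 °C
Reagents that add atoms: none
Why: Burgess dehydration (syn Ei elimination under neutral, non-ionising conditions): only the methyl hydrogens reach the syn-periplanar geometry without eclipsing the benzhydryl group against the gem-dimethyl unit, which gives the isopropenyl alkene and leaves the stereocentre untouched.

Step 6
Reactants: 10 (3S)-4,4-bis(3,4-dimethoxyphenyl)-2,3-dimethylbut-1-ene
Product: 11 (1R,2S)-1-(3,4-dimethoxyphenyl)-6,7-dimethoxy-2,3-dimethyl-1,2-dihydronaphthalene (target)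
Conditions: 9-mesityl-10-methylacridinium BF4 (5 mol%), Co(dmgH)2(py)Cl (5 mol%), DCE/HFIP 4:1 (0.02 M), 450 nm LEDs, Ar, 25 °C, no base; stopped at about 80% conversion
Reagents that add atoms: none
Why: Proposed new method: an acceptorless dehydrogenative 6-endo arene–alkene annulation (intramolecular C(sp2)–H alkenylation). The excited acridinium (about +2.0 V vs SCE) oxidises one veratryl ring (about +1.4 V) to its radical cation; the ring carbon para to OMe adds to the unsubstituted alkene terminus (anti-Markovnikov, 6-endo) to give an arenium ion with a tertiary C3 radical; proton loss rearomatises; cobaloxime Co(II) removes the benzylic C4–H to give the conjugated C3=C4 alkene, and the Co(III)–H releases H2. The two aryl groups on C1 are diastereotopic, and the lactate-derived C2 methyl selects the half-chair with the spectator aryl pseudoaxial (no peri clash) and the C2 methyl pseudoaxial (no A1,2 strain with the C3 methyl), i.e. trans, which sets C1 as R. The closest known reaction types are acridinium/cobaloxime dehydrogenative alkene functionalisation via radical cations and anti-Markovnikov photoredox hydrofunctionalisation of alkenes; neither has been shown for a diastereotopic-group-selective 6-endo C–H alkenylation by an unactivated 1,1-dialkyl alkene.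

**Compound list**
1 | veratrole (1,2-dimethoxybenzene) | COc1ccccc1OC | starting material
2 | 3,4-dimethoxybenzyl alcohol | COc1ccc(CO)cc1OC | starting material
3 | bis(3,4-dimethoxyphenyl)methane | COc1ccc(Cc2ccc(OC)c(OC)c2)cc1OC | intermediate
4 | ethyl (S)-lactate | C[C@H](O)C(=O)OCC | starting material
5 | ethyl (2S)-2-{[(trifluoromethyl)sulfonyl]oxy}propanoate | C[C@H](OS(=O)(=O)C(F)(F)F)C(=O)OCC | intermediate
6 | lithium bis(3,4-dimethoxyphenyl)methanide | [Li+].COc1ccc([CH-]c2ccc(OC)c(OC)c2)cc1OC | intermediate (not isolated)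
7 | ethyl (2S)-3,3-bis(3,4-dimethoxyphenyl)-2-methylpropanoate | CCOC(=O)[C@H](C(c1ccc(OC)c(OC)c1)c1ccc(OC)c(OC)c1)C | intermediate
8 | (3S)-4,4-bis(3,4-dimethoxyphenyl)-3-methylbutan-2-one | CC(=O)[C@H](C(c1ccc(OC)c(OC)c1)c1ccc(OC)c(OC)c1)C | intermediate (not isolated)
9 | (3S)-4,4-bis(3,4-dimethoxyphenyl)-2,3-dimethylbutan-2-ol | CC(C)(O)[C@H](C(c1ccc(OC)c(OC)c1)c1ccc(OC)c(OC)c1)C | intermediate
10 | (3S)-4,4-bis(3,4-dimethoxyphenyl)-2,3-dimethylbut-1-ene | C=C(C)[C@H](C(c1ccc(OC)c(OC)c1)c1ccc(OC)c(OC)c1)C | intermediate
11 | (1R,2S)-1-(3,4-dimethoxyphenyl)-6,7-dimethoxy-2,3-dimethyl-1,2-dihydronaphthalene | COc1ccc([C@@H]2c3cc(OC)c(OC)cc3C=C(C)[C@H]2C)cc1OC | target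

**Totals**
Total step count: 6. Longest linear sequence: 5 (4 → 5 → 7 → 9 → 10 → 11).

**Three steps most likely to fail**

Step 6 (the proposed new step). The product styrene is easier to oxidise than the veratryl rings, so over-oxidation to the 1-arylnaphthalene is the main danger. Other risks are deprotonation of the radical cation at the doubly benzylic C1–H, alkene regioisomers from the C3 radical, and a modest trans/cis ratio. The fallback uses known chemistry, sets out from 10 and comes back at 11. Anti-Markovnikov hydroboration–oxidation of 10 (9-BBN, THF; then NaOH, H2O2) gives (3S)-4,4-bis(3,4-dimethoxyphenyl)-2,3-dimethylbutan-1-ol F1 as a mixture of C2 epimers. Dess–Martin oxidation gives (3S)-4,4-bis(3,4-dimethoxyphenyl)-2,3-dimethylbutanal F2. Catalytic p-TsOH in toluene at 60 °C then effects intramolecular Friedel–Crafts hydroxyalkylation and dehydration (Bradsher-type cyclodehydration) to 11. The epimeric centre vanishes in the dehydration, and the same trans preference decides which aryl group closes.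

Step 3. The anion is strongly basic, so proton transfer from the α-H of the triflate, elimination to acrylate, or partial loss of ee can compete with SN2. The fallback sets out from 3 (as its anion 6) and comes back at 10. Purchased (2S,3S)-butane-2,3-diol F3 is treated with SOCl2 to give the cyclic sulfite (4S,5S)-4,5-dimethyl-1,3,2-dioxathiolane 2-oxide F4. Oxidation (RuCl3 cat., NaIO4) gives the cyclic sulfate (4S,5S)-4,5-dimethyl-1,3,2-dioxathiolane 2,2-dioxide F5, a non-enolisable and very reactive electrophile. Anion 6 opens it with inversion to lithium (2S,3S)-4,4-bis(3,4-dimethoxyphenyl)-3-methylbutan-2-yl sulfate F6, which is hydrolysed without isolation (cat. H2SO4, THF/H2O) to (2S,3S)-4,4-bis(3,4-dimethoxyphenyl)-3-methylbutan-2-ol F7. Dess–Martin oxidation gives ketone 8, here isolated, and Wittig methylenation (Ph3P=CH2, THF, −78 → 0 °C) gives 10.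

Step 5. The dehydration may give some tetrasubstituted (Zaitsev) alkene, which destroys C2, or an indane by cationic cyclisation if the sulfamate ionises. The fallback sets out from 7 and comes back at 10 without any cationic intermediate. Ester 7 is converted with MeNH(OMe)·HCl and i-PrMgCl (THF, −20 °C) into the Weinreb amide (2S)-3,3-bis(3,4-dimethoxyphenyl)-N-methoxy-N,2-dimethylpropanamide F8. MeMgBr stops cleanly at ketone 8, and regiospecific Wittig methylenation (Ph3P=CH2, THF, −78 → 0 °C) gives 10.

**Further compounds**
F1 | step 6 | (3S)-4,4-bis(3,4-dimethoxyphenyl)-2,3-dimethylbutan-1-ol (C2 epimers) | OCC(C)[C@H](C(c1ccc(OC)c(OC)c1)c1ccc(OC)c(OC)c1)C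
F2 | step 6 | (3S)-4,4-bis(3,4-dimethoxyphenyl)-2,3-dimethylbutanal (C2 epimers) | O=CC(C)[C@H](C(c1ccc(OC)c(OC)c1)c1ccc(OC)c(OC)c1)C
F3 | step 3 | (2S,3S)-butane-2,3-diol (purchased) | C[C@H](O)[C@H](C)O
F4 | step 3 | (4S,5S)-4,5-dimethyl-1,3,2-dioxathiolane 2-oxide | C[C@@H]1OS(=O)O[C@H]1C
F5 | step 3 | (4S,5S)-4,5-dimethyl-1,3,2-dioxathiolane 2,2-dioxide | C[C@@H]1OS(=O)(=O)O[C@H]1C
F6 | step 3 | lithium (2S,3S)-4,4-bis(3,4-dimethoxyphenyl)-3-methylbutan-2-yl sulfate (not isolated) | C[C@H](OS(=O)(=O)[O-])[C@H](C(c1ccc(OC)c(OC)c1)c1ccc(OC)c(OC)c1)C.[Li+]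
F7 | step 3 | (2S,3S)-4,4-bis(3,4-dimethoxyphenyl)-3-methylbutan-2-ol | C[C@H](O)[C@H](C(c1ccc(OC)c(OC)c1)c1ccc(OC)c(OC)c1)C
F8 | step 5 | (2S)-3,3-bis(3,4-dimethoxyphenyl)-N-methoxy-N,2-dimethylpropanamide | CON(C)C(=O)[C@H](C(c1ccc(OC)c(OC)c1)c1ccc(OC)c(OC)c1)C
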